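The isoflavone is cut at the C8a–O1 and C4a–C4 bonds, which leads back to a ring A aryne and 4-(methoxymethoxy)phenylacetic acid. The key step exploits the fact that the carbonyl carbon C4 and the ring oxygen O1 sit on the adjacent ring A atoms C4a and C8a, with the 5-OMe next to C4a to steer the addition. In one operation it attaches the phenol oxygen and the arylacetyl group, giving the ortho-hydroxy deoxybenzoin that ring C closure needs. Its precursor is a fully substituted ring A ortho-(trimethylsilyl)aryl triflate (silicon on C4a, triflate on C8a) carrying the 5-OMe, the MOM-protected (S)-hydroxyalkyl chain at C6, the 7-OMOM group and the C8 prenyl group.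

Key step: step 15

Remarks on the chemistry:
- Ring A positions are named by the isoflavone numbering of the target (C4a, C5 to C8, C8a) from the first intermediate on.
- MOM = methoxymethyl, EE = 1-ethoxyethyl, TIPS = triisopropylsilyl, Tf = trifluoromethanesulfonyl.
- Compounds 12, 14, 15, 16 and 17 carry the EE acetal and are assumed to be handled as mixtures of the two epimers at the acetal carbon. That centre is left undefined in their SMILES and is removed in step 12.
- Organolithium intermediates are drawn as monomers.
- A TIPS ether on the C8a oxygen screens both of its ortho positions, so it is used only for the C6 lithiation and is then exchanged for the chelating EE acetal before C8 and C4a are addressed.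
- The C4a–Si bond of this electron-rich ring is acid-labile, so silicon is introduced last and only base or fluoride follows it.

Step 1
Reactants: 1 L-valine
Product: 2 (2S)-2-chloro-3-methylbutanoic acid
Conditions: NaNO2, 5 M HCl (aq), 0 °C → rt
Reagents that add atoms: hydrochloric acid, Cl
Why: Diazotisation with participation of the neighbouring carboxylate (α-lactone, two inversions) should replace NH2 by Cl with net retention, so the (S) configuration of 1 is kept.

Step 2
Reactants: 2 (2S)-2-chloro-3-methylbutanoic acid
Product: 3 (2S)-2-chloro-3-methylbutan-1-ol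
Conditions: LiAlH4, Et2O, 0 °C
Reagents that add atoms: none
Why: Hydride reduction of the carboxylic acid to the primary alcohol should leave the chlorine-bearing stereocentre untouched at low temperature.

Step 3
Reactants: 3 (2S)-2-chloro-3-methylbutan-1-ol
Product: 4 (2R)-2-(propan-2-yl)oxirane
Conditions: KOH, H2O, 20 → 50 °C, product distilled into a cold trap
Reagents that add atoms: none
Why: Intramolecular Williamson etherification (SN2 closure of the alkoxide on C2) should invert the stereocentre cleanly, turning the (S)-chlorohydrin into the (R)-epoxide.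

Step 4
Reactants: 5 5-methoxyresorcinol
Product: 6 3-methoxy-5-(triisopropylsilyloxy)phenol
Conditions: TIPSCl (1.0 equiv), imidazole, DMF, 0 °C
Reagents that add atoms: chlorotriisopropylsilane, CC(C)[Si](Cl)(C(C)C)C(C)C
Why: Statistical monosilylation of the symmetric diol with a bulky silyl chloride should give mainly the mono-ether, with diol and bis-ether separable and recyclable; the OTIPS group later screens both of its ortho positions from lithiation.

Step 5
Reactants: 6 3-methoxy-5-(triisopropylsilyloxy)phenol
Product: 7 1-methoxy-3-(methoxymethoxy)-5-(triisopropylsilyloxy)benzene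
Conditions: MOMCl, iPr2NEt, CH2Cl2, 0 °C → rt
Reagents that add atoms: chloromethyl methyl ether, COCCl
Why: Base-mediated O-alkylation of the remaining phenol with the α-chloro ether (Williamson type) should proceed without touching the silyl ether.

Step 6
Reactants: 7 1-methoxy-3-(methoxymethoxy)-5-(triisopropylsilyloxy)benzene; 4 (2R)-2-(propan-2-yl)oxirane
Product: 9 (2S)-1-[2-methoxy-6-(methoxymethoxy)-4-(triisopropylsilyloxy)phenyl]-3-methylbutan-2-ol, via C6 aryllithium 8 (not isolated)
Conditions: n-BuLi, THF, 0 °C; then BF3·OEt2, 4, −78 °C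
Reagents that add atoms: none
Why: Directed ortho-metalation should occur only at C6, the one ring CH flanked by OMe and OMOM and not screened by OTIPS, and the aryllithium should open the BF3-activated epoxide by SN2 attack at its CH2 terminus, so the stereocentre of 4 is carried over unchanged and appears as the (S)-carbinol.

Step 7
Reactants: 9 (2S)-1-[2-methoxy-6-(methoxymethoxy)-4-(triisopropylsilyloxy)phenyl]-3-methylbutan-2-ol
Product: 10 1-methoxy-3-(methoxymethoxy)-2-[(2S)-2-(methoxymethoxy)-3-methylbutyl]-5-(triisopropylsilyloxy)benzene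
Conditions: MOMCl, iPr2NEt, Bu4NI (cat.), CH2Cl2, 40 °C
Reagents that add atoms: chloromethyl methyl ether, COCCl
Why: O-Alkylation of the secondary alcohol (MOM ether formation) does not involve the C–O bond of the stereocentre, so the configuration is retained.

Step 8
Reactants: 10 1-methoxy-3-(methoxymethoxy)-2-[(2S)-2-(methoxymethoxy)-3-methylbutyl]-5-(triisopropylsilyloxy)benzene
Product: 11 3-methoxy-5-(methoxymethoxy)-4-[(2S)-2-(methoxymethoxy)-3-methylbutyl]phenol
Conditions: Bu4NF, THF, 0 °C
Reagents that add atoms: none
Why: Fluoride-induced desilylation, driven by the strong Si–F bond, should free the C8a phenol while the MOM acetals are inert.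

Step 9
Reactants: 11 3-methoxy-5-(methoxymethoxy)-4-[(2S)-2-(methoxymethoxy)-3-methylbutyl]phenol
Product: 12 1-(1-ethoxyethoxy)-3-methoxy-5-(methoxymethoxy)-4-[(2S)-2-(methoxymethoxy)-3-methylbutyl]benzene
Conditions: ethyl vinyl ether, pyridinium p-toluenesulfonate (cat.), CH2Cl2, rt
Reagents that add atoms: ethyl vinyl ether, C=COCC
Why: Acid-catalysed addition of the phenol to the enol ether (acetalisation) should install a chelating acetal that directs lithiation like OMOM yet is far more acid-labile; the new acetal centre forms without control and is of no consequence.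

Step 10
Reactants: 12 1-(1-ethoxyethoxy)-3-methoxy-5-(methoxymethoxy)-4-[(2S)-2-(methoxymethoxy)-3-methylbutyl]benzene; 13 prenyl bromide
Product: 15 1-(1-ethoxyethoxy)-5-methoxy-3-(methoxymethoxy)-4-[(2S)-2-(methoxymethoxy)-3-methylbutyl]-2-(3-methylbut-2-en-1-yl)benzene, via C8 aryllithium 14 (not isolated)
Conditions: n-BuLi, THF, 0 °C; then CuI (10 mol%), 13, −78 °C → rt
Reagents that add atoms: none
Why: Directed ortho-metalation should favour C8, which lies between two chelating acetal groups, over C4a, whose second neighbour is an OMe group turned away from it by the C6 chain, and copper-catalysed SN2 allylation of the aryllithium at the primary carbon of 13 then installs the prenyl group.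

Step 11
Reactants: 15 1-(1-ethoxyethoxy)-5-methoxy-3-(methoxymethoxy)-4-[(2S)-2-(methoxymethoxy)-3-methylbutyl]-2-(3-methylbut-2-en-1-yl)benzene
Product: 17 1-bromo-2-(1-ethoxyethoxy)-6-methoxy-4-(methoxymethoxy)-5-[(2S)-2-(methoxymethoxy)-3-methylbutyl]-3-(3-methylbut-2-en-1-yl)benzene, via C4a aryllithium 16 (not isolated)
Conditions: n-BuLi, THF, 0 °C; then BrCl2C–CCl2Br, −78 °C
Reagents that add atoms: 1,2-dibromo-1,1,2,2-tetrachloroethane, ClC(Cl)(Br)C(Cl)(Cl)Br
Why: The last ring CH, at C4a between OEE and OMe, should be removed by directed ortho-metalation and the aryllithium brominated by halogen transfer from a reagent that releases no Br2, so the prenyl double bond is spared.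

Step 12
Reactants: 17 1-bromo-2-(1-ethoxyethoxy)-6-methoxy-4-(methoxymethoxy)-5-[(2S)-2-(methoxymethoxy)-3-methylbutyl]-3-(3-methylbut-2-en-1-yl)benzene
Product: 18 2-bromo-3-methoxy-5-(methoxymethoxy)-4-[(2S)-2-(methoxymethoxy)-3-methylbutyl]-6-(3-methylbut-2-en-1-yl)phenol
Conditions: pyridinium p-toluenesulfonate (cat.), MeOH, rt
Reagents that add atoms: none
Why: Acid-catalysed transacetalisation in methanol should cleave the acetaldehyde-derived EE acetal selectively, since it ionises much faster than the formaldehyde-derived MOM groups, which remain.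

Step 13
Reactants: 18 2-bromo-3-methoxy-5-(methoxymethoxy)-4-[(2S)-2-(methoxymethoxy)-3-methylbutyl]-6-(3-methylbut-2-en-1-yl)phenol
Product: 21 3-methoxy-5-(methoxymethoxy)-4-[(2S)-2-(methoxymethoxy)-3-methylbutyl]-6-(3-methylbut-2-en-1-yl)-2-(trimethylsilyl)phenyl trifluoromethanesulfonate, via aryl silyl ether 19 (not isolated), via lithium silylphenoxide 20 (not isolated)
Conditions: (Me3Si)2NH, THF, 65 °C, then evaporation; n-BuLi, THF, −78 °C; Tf2O, −78 °C
Reagents that add atoms: hexamethyldisilazane, C[Si](C)(C)N[Si](C)(C)C; trifluoromethanesulfonic anhydride, O=S(=O)(OS(=O)(=O)C(F)(F)F)C(F)(F)F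
Why: O-Silylation followed by bromine–lithium exchange should trigger the 1,3 O-to-C silyl shift (retro-Brook rearrangement) to the lithium 2-silylphenoxide, which Tf2O traps at oxygen; exchange is much faster than any deprotonation, so the prenyl and MOM groups are tolerated.

Step 14
Reactants: 22 4-hydroxyphenylacetic acid
Product: 24 [4-(methoxymethoxy)phenyl]acetic acid, via MOM ester 23 (not isolated)
Conditions: MOMCl (2.5 equiv), iPr2NEt, CH2Cl2, 0 °C → rt; then LiOH, THF/H2O, rt; 1 M HCl to pH 4, 0 °C
Reagents that add atoms: chloromethyl methyl ether, COCCl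
Why: Double O-alkylation gives the aryl MOM ether and the MOM ester, and saponification of the much more labile acyloxymethyl ester then returns the acid with the aryl MOM ether intact.

Step 15
Reactants: 21 3-methoxy-5-(methoxymethoxy)-4-[(2S)-2-(methoxymethoxy)-3-methylbutyl]-6-(3-methylbut-2-en-1-yl)-2-(trimethylsilyl)phenyl trifluoromethanesulfonate; 24 [4-(methoxymethoxy)phenyl]acetic acid
Product: 26 1-{2-hydroxy-6-methoxy-4-(methoxymethoxy)-5-[(2S)-2-(methoxymethoxy)-3-methylbutyl]-3-(3-methylbut-2-en-1-yl)phenyl}-2-[4-(methoxymethoxy)phenyl]ethan-1-one, via ring A aryne 25 (not isolated)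
Conditions: CsF (5 equiv), THF, 24 (2 equiv) stirred with the CsF at rt, then 21, sealed tube, 110 °C
Reagents that add atoms: none
Why: Fluoride-induced loss of the silyl group and of triflate from the neighbouring carbon should generate aryne 25 (C4a–C8a triple bond), to which the cesium carboxylate of 24, formed beforehand by the excess CsF, adds through oxygen at C8a. The carbanion thereby created at C4a adds to the carbonyl group of the aryl ester it now belongs to, and the strained four-membered alkoxide reopens by breaking the bond between the acyl carbon and the C8a-bound oxygen, a net anionic O-to-C acyl shift that leaves the ketone on C4a and the phenoxide on C8a. The closest known reaction type is the fluoride-triggered insertion of arynes into the C–O bond of carboxylic acids, which delivers ortho-hydroxyaryl ketones. No ring is closed, the four-membered adduct being only transient, and no stereocentre is formed, the (S)-carbinol in the C6 chain being remote from the reacting carbons. The step needs oxygen attack at C8a and not at C4a, which the electronegative 5-OMe group beside C4a should secure by distorting the aryne so that the charge develops next to it, an electronic preference expected to outweigh the opposing steric demand of the C8 prenyl group. It also needs acyl transfer to outrun protonation of the C4a anion and arylation of the product phenoxide, which the aprotic medium, the intramolecular ester carbonyl and the excess of carboxylate should secure.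

Step 16
Reactants: 26 1-{2-hydroxy-6-methoxy-4-(methoxymethoxy)-5-[(2S)-2-(methoxymethoxy)-3-methylbutyl]-3-(3-methylbut-2-en-1-yl)phenyl}-2-[4-(methoxymethoxy)phenyl]ethan-1-one
Product: 28 5-methoxy-7-(methoxymethoxy)-6-[(2S)-2-(methoxymethoxy)-3-methylbutyl]-3-[4-(methoxymethoxy)phenyl]-8-(3-methylbut-2-en-1-yl)-4H-chromen-4-one, via enaminone 27 (not isolated)
Conditions: Me2NCH(OMe)2, toluene, 90 °C
Reagents that add atoms: N,N-dimethylformamide dimethyl acetal, COC(OC)N(C)C
Why: Condensation of the activated methylene with the amide acetal gives the enaminone, whose β-carbon is attacked by the neighbouring C8a phenol (6-endo-trig addition–elimination) with loss of dimethylamine, the standard deoxybenzoin route to ring C of an isoflavone.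

Step 17
Reactants: 28 5-methoxy-7-(methoxymethoxy)-6-[(2S)-2-(methoxymethoxy)-3-methylbutyl]-3-[4-(methoxymethoxy)phenyl]-8-(3-methylbut-2-en-1-yl)-4H-chromen-4-one
Product: 29 7-hydroxy-6-[(2S)-2-hydroxy-3-methylbutyl]-3-(4-hydroxyphenyl)-5-methoxy-8-(3-methylbut-2-en-1-yl)-4H-chromen-4-one (CNP0323282.1)
Conditions: 3 M HCl (aq), MeOH/THF, 45 °C
Reagents that add atoms: none
Why: Acid-catalysed acetal exchange with methanol should remove the two aryl and the one alkyl MOM group without breaking the C–O bond of the stereocentre, so the (S)-carbinol is retained, while the 5-OMe ether and the chromone are stable.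

Compound list
1 | L-valine, (2S)-2-amino-3-methylbutanoic acid | CC(C)[C@H](N)C(=O)O | starting material
2 | (2S)-2-chloro-3-methylbutanoic acid | CC(C)[C@H](Cl)C(=O)O | intermediate
3 | (2S)-2-chloro-3-methylbutan-1-ol | CC(C)[C@H](Cl)CO | intermediate
4 | (2R)-2-(propan-2-yl)oxirane | CC(C)[C@@H]1CO1 | intermediate
5 | 5-methoxyresorcinol | COc1cc(O)cc(O)c1 | starting material
6 | 3-methoxy-5-(triisopropylsilyloxy)phenol | COc1cc(O)cc(O[Si](C(C)C)(C(C)C)C(C)C)c1 | intermediate
7 | 1-methoxy-3-(methoxymethoxy)-5-(triisopropylsilyloxy)benzene | COCOc1cc(OC)cc(O[Si](C(C)C)(C(C)C)C(C)C)c1 | intermediate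
8 | [2-methoxy-6-(methoxymethoxy)-4-(triisopropylsilyloxy)phenyl]lithium (C6 aryllithium) | [Li]c1c(OC)cc(O[Si](C(C)C)(C(C)C)C(C)C)cc1OCOC | intermediate (not isolated)
9 | (2S)-1-[2-methoxy-6-(methoxymethoxy)-4-(triisopropylsilyloxy)phenyl]-3-methylbutan-2-ol | COc1cc(O[Si](C(C)C)(C(C)C)C(C)C)cc(OCOC)c1C[C@H](O)C(C)C | intermediate
10 | 1-methoxy-3-(methoxymethoxy)-2-[(2S)-2-(methoxymethoxy)-3-methylbutyl]-5-(triisopropylsilyloxy)benzene | COc1cc(O[Si](C(C)C)(C(C)C)C(C)C)cc(OCOC)c1C[C@H](OCOC)C(C)C | intermediate
11 | 3-methoxy-5-(methoxymethoxy)-4-[(2S)-2-(methoxymethoxy)-3-methylbutyl]phenol | COc1cc(O)cc(OCOC)c1C[C@H](OCOC)C(C)C | intermediate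
12 | 1-(1-ethoxyethoxy)-3-methoxy-5-(methoxymethoxy)-4-[(2S)-2-(methoxymethoxy)-3-methylbutyl]benzene (both acetal epimers) | CCOC(C)Oc1cc(OC)c(C[C@H](OCOC)C(C)C)c(OCOC)c1 | intermediate
13 | prenyl bromide, 1-bromo-3-methylbut-2-ene | CC(C)=CCBr | starting material
14 | C8 aryllithium of 12, lithium on the carbon between OEE and OMOM | CCOC(C)Oc1cc(OC)c(C[C@H](OCOC)C(C)C)c(OCOC)c1[Li] | intermediate (not isolated)
15 | 1-(1-ethoxyethoxy)-5-methoxy-3-(methoxymethoxy)-4-[(2S)-2-(methoxymethoxy)-3-methylbutyl]-2-(3-methylbut-2-en-1-yl)benzene | CCOC(C)Oc1cc(OC)c(C[C@H](OCOC)C(C)C)c(OCOC)c1CC=C(C)C | intermediate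
16 | C4a aryllithium of 15, lithium on the carbon between OEE and OMe | CCOC(C)Oc1c([Li])c(OC)c(C[C@H](OCOC)C(C)C)c(OCOC)c1CC=C(C)C | intermediate (not isolated)
17 | 1-bromo-2-(1-ethoxyethoxy)-6-methoxy-4-(methoxymethoxy)-5-[(2S)-2-(methoxymethoxy)-3-methylbutyl]-3-(3-methylbut-2-en-1-yl)benzene | CCOC(C)Oc1c(Br)c(OC)c(C[C@H](OCOC)C(C)C)c(OCOC)c1CC=C(C)C | intermediate
18 | 2-bromo-3-methoxy-5-(methoxymethoxy)-4-[(2S)-2-(methoxymethoxy)-3-methylbutyl]-6-(3-methylbut-2-en-1-yl)phenol | Oc1c(Br)c(OC)c(C[C@H](OCOC)C(C)C)c(OCOC)c1CC=C(C)C | intermediate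
19 | trimethylsilyl ether of 18 | C[Si](C)(C)Oc1c(Br)c(OC)c(C[C@H](OCOC)C(C)C)c(OCOC)c1CC=C(C)C | intermediate (not isolated)
20 | lithium 3-methoxy-5-(methoxymethoxy)-4-[(2S)-2-(methoxymethoxy)-3-methylbutyl]-6-(3-methylbut-2-en-1-yl)-2-(trimethylsilyl)phenoxide | [Li]Oc1c([Si](C)(C)C)c(OC)c(C[C@H](OCOC)C(C)C)c(OCOC)c1CC=C(C)C | intermediate (not isolated)
21 | 3-methoxy-5-(methoxymethoxy)-4-[(2S)-2-(methoxymethoxy)-3-methylbutyl]-6-(3-methylbut-2-en-1-yl)-2-(trimethylsilyl)phenyl trifluoromethanesulfonate (aryne precursor) | COc1c(C[C@H](OCOC)C(C)C)c(OCOC)c(CC=C(C)C)c(OS(=O)(=O)C(F)(F)F)c1[Si](C)(C)C | intermediate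
22 | 4-hydroxyphenylacetic acid | OC(=O)Cc1ccc(O)cc1 | starting material
23 | methoxymethyl [4-(methoxymethoxy)phenyl]acetate | COCOC(=O)Cc1ccc(OCOC)cc1 | intermediate (not isolated)
24 | [4-(methoxymethoxy)phenyl]acetic acid | COCOc1ccc(CC(=O)O)cc1 | intermediate
25 | ring A aryne: 3-methoxy-5-(methoxymethoxy)-4-[(2S)-2-(methoxymethoxy)-3-methylbutyl]-6-(3-methylbut-2-en-1-yl)-1,2-didehydrobenzene (triple bond C4a–C8a) | COC1=C(C[C@H](OCOC)C(C)C)C(OCOC)=C(CC=C(C)C)C#C1 | intermediate (not isolated)
26 | 1-{2-hydroxy-6-methoxy-4-(methoxymethoxy)-5-[(2S)-2-(methoxymethoxy)-3-methylbutyl]-3-(3-methylbut-2-en-1-yl)phenyl}-2-[4-(methoxymethoxy)phenyl]ethan-1-one | COc1c(C[C@H](OCOC)C(C)C)c(OCOC)c(CC=C(C)C)c(O)c1C(=O)Cc1ccc(OCOC)cc1 | intermediate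
27 | enaminone: 3-(dimethylamino)-2-[4-(methoxymethoxy)phenyl]prop-2-en-1-one bearing the aryl group of 26 at C1 (alkene geometry not defined) | COc1c(C[C@H](OCOC)C(C)C)c(OCOC)c(CC=C(C)C)c(O)c1C(=O)C(=CN(C)C)c1ccc(OCOC)cc1 | intermediate (not isolated)
28 | 5-methoxy-7-(methoxymethoxy)-6-[(2S)-2-(methoxymethoxy)-3-methylbutyl]-3-[4-(methoxymethoxy)phenyl]-8-(3-methylbut-2-en-1-yl)-4H-chromen-4-one | COc1c(C[C@H](OCOC)C(C)C)c(OCOC)c(CC=C(C)C)c2occ(-c3ccc(OCOC)cc3)c(=O)c12 | intermediate
29 | 7-hydroxy-6-[(2S)-2-hydroxy-3-methylbutyl]-3-(4-hydroxyphenyl)-5-methoxy-8-(3-methylbut-2-en-1-yl)-4H-chromen-4-one | COc1c(C[C@H](O)C(C)C)c(O)c(CC=C(C)C)c2occ(-c3ccc(O)cc3)c(=O)c12 | target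

Total step count: 17.
Longest linear sequence: 14 steps (steps 1–3, 6–13 and 15–17, from L-valine); from 5-methoxyresorcinol the line is 13 steps.

Steps most likely to fail

1. Step 15. The carboxylate may add to the wrong aryne carbon. The C4a anion may be protonated before it takes the acyl group, which stops at the aryl ester. The product phenoxide may be arylated by a second aryne, and the crowded aryne may form only sluggishly. Fallback, from 17 and 24, back to the route at 26: acid 24 would be converted with 1,1′-carbonyldiimidazole and N,O-dimethylhydroxylamine hydrochloride into N-methoxy-N-methyl-2-[4-(methoxymethoxy)phenyl]acetamide F1. Bromide 17 would undergo bromine–lithium exchange (n-BuLi, THF, −78 °C) to aryllithium 16, which would be added to F1 at −78 °C (Weinreb ketone synthesis) to give 1-{2-(1-ethoxyethoxy)-6-methoxy-4-(methoxymethoxy)-5-[(2S)-2-(methoxymethoxy)-3-methylbutyl]-3-(3-methylbut-2-en-1-yl)phenyl}-2-[4-(methoxymethoxy)phenyl]ethan-1-one F2. Pyridinium p-toluenesulfonate in methanol, as in step 12, would then release the phenol and give 26.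

2. Step 10. The doubly flanked aryllithium may couple slowly with the trisubstituted allylic bromide, attack its tertiary terminus (allylic transposition) or exchange halogen with it instead of substituting. Fallback, from 12, back to the route at 15: aryllithium 14, made as in step 10, would be quenched with allyl bromide, which has no such regiochemical ambiguity, to give 1-(1-ethoxyethoxy)-5-methoxy-3-(methoxymethoxy)-4-[(2S)-2-(methoxymethoxy)-3-methylbutyl]-2-(prop-2-en-1-yl)benzene F3. Olefin cross-metathesis of F3 with 2-methylbut-2-ene (second-generation Grubbs catalyst, CH2Cl2, 40 °C) would then build the trisubstituted alkene and give 15.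

3. Step 11. The base may deprotonate the benzylic, allylic CH2 of the prenyl group, or the benzylic CH2 of the C6 chain with β-elimination of the MOM-oxy group, in competition with removal of the C4a ring proton. Fallback, from 15, back to the route at 17: the bromine would be introduced without base by electrophilic aromatic substitution at the only free ring position, using N-bromosuccinimide buffered with NaHCO3 in MeCN at −40 °C. The tri-oxygenated ring should react far faster than the isolated alkene in the absence of a protic nucleophile. This fallback makes no new compound (entry F0).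

Further compounds
F1 | step 15 | N-methoxy-N-methyl-2-[4-(methoxymethoxy)phenyl]acetamide | COCOc1ccc(CC(=O)N(C)OC)cc1
F2 | step 15 | 1-{2-(1-ethoxyethoxy)-6-methoxy-4-(methoxymethoxy)-5-[(2S)-2-(methoxymethoxy)-3-methylbutyl]-3-(3-methylbut-2-en-1-yl)phenyl}-2-[4-(methoxymethoxy)phenyl]ethan-1-one (both acetal epimers) | CCOC(C)Oc1c(C(=O)Cc2ccc(OCOC)cc2)c(OC)c(C[C@H](OCOC)C(C)C)c(OCOC)c1CC=C(C)C
F3 | step 10 | 1-(1-ethoxyethoxy)-5-methoxy-3-(methoxymethoxy)-4-[(2S)-2-(methoxymethoxy)-3-methylbutyl]-2-(prop-2-en-1-yl)benzene (both acetal epimers) | CCOC(C)Oc1cc(OC)c(C[C@H](OCOC)C(C)C)c(OCOC)c1CC=C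
F0 | step 11 | none | none
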